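The route rests on making ring A by its C1–C2 bond. A ring B cyclohexanone carries a neopentyl iodide (C1 on quaternary C10) and, on C5, the gem-dimethyl carbon C4 bearing a (Z)-1,2-dichlorovinyl group (C3=C2). A 6-endo radical cyclisation then builds the trans-decalin and both chlorine-bearing stereocentres in one operation. It exploits the trans-diequatorial C2/C3 dichloride of ring A between quaternary C4 and C10: a chair transition state places the C2 chlorine equatorial, axial hydrogen delivery does the same at C3, and E/Z isomers of the alkene converge. Ring B comes from (R)-5-methylcyclohexenone; an Evans aldol and imide closure complete the side chain.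

Key step: step 12

Remark: labdane numbering (C1–C20) is used for every intermediate; β is the face of the C10 methyl group; PMB = 4-methoxybenzyl.
Assumption: (R)-5-methylcyclohex-2-en-1-one is taken as a purchasable building block (it is otherwise three known steps from (R)-(+)-pulegone).

Step 1
Reactants: 1 (R)-5-methylcyclohex-2-en-1-one; 2 tert-butyl bromoacetate
Product: 4 tert-butyl 2-[(1S,6R)-6-methyl-2-oxocyclohex-3-en-1-yl]acetate (C9 chain β and trans to the C8 methyl), via lithium dienolate 3 (not isolated)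
Conditions: LiN(iPr)2, THF, −78 °C; then 2, DMPU, −78 → −20 °C
Reagents that add atoms: none
Why: Kinetic deprotonation gives the cross-conjugated α′-enolate and its SN2 alkylation (enolate alkylation) occurs anti to the neighbouring C8 methyl group, which sets C9 with the acetate chain trans to that methyl, while the enolisable C9 lets any cis isomer equilibrate to the same diequatorial product.

Step 2
Reactants: 5 (4-methoxyphenyl)methanol; 6 tributyl(iodomethyl)stannane
Product: 7 tributyl{[(4-methoxybenzyl)oxy]methyl}stannane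
Conditions: NaH, THF–DMF, 0 °C → rt
Reagents that add atoms: none
Why: Williamson ether synthesis, in which the alkoxide displaces iodide from the unhindered primary α-stannyl carbon.

Step 3
Reactants: 4 tert-butyl 2-[(1S,6R)-6-methyl-2-oxocyclohex-3-en-1-yl]acetate; 7 tributyl{[(4-methoxybenzyl)oxy]methyl}stannane
Product: 9 tert-butyl 2-[(1S,6R)-2-hydroxy-2-{[(4-methoxybenzyl)oxy]methyl}-6-methylcyclohex-3-en-1-yl]acetate (both C10 carbinol epimers), via alkoxymethyllithium 8 (not isolated)
Conditions: 7, n-BuLi, THF, −78 °C; then CeCl3 and 4, −78 °C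
Reagents that add atoms: none
Why: Tin–lithium exchange gives the α-alkoxymethyllithium, whose 1,2-addition to the enone carbonyl (made non-basic by CeCl3 so that C9 is not enolised and the tert-butyl ester is left alone) installs C1 on C10, the carbinol configuration being irrelevant because C10 becomes sp2 in step 4.

Step 4
Reactants: 9 tertiary allylic alcohol
Product: 10 tert-butyl 2-[(1S,6R)-2-{[(4-methoxybenzyl)oxy]methyl}-6-methyl-4-oxocyclohex-2-en-1-yl]acetate (C6 ketone, C5=C10 alkene with C1 on C10)
Conditions: pyridinium chlorochromate [C5H5NH][CrO3Cl], 4 Å sieves, CH2Cl2, rt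
Reagents that add atoms: pyridinium chlorochromate, [O-][Cr](=O)(=O)Cl.c1cc[nH+]cc1
Why: Dauben–Babler oxidative transposition, in which the tertiary allylic chromate ester undergoes a [3,3] shift and is oxidised to the enone that now has C6 as carbonyl and C1 on the β-carbon C10.

Step 5
Reactants: 10 transposed enone
Product: 11 tert-butyl 2-[(1S,2R,6R)-2-{[(4-methoxybenzyl)oxy]methyl}-2,6-dimethyl-4-(trimethylsilyloxy)cyclohex-3-en-1-yl]acetate (C10: methyl β and CH2OPMB α; C5=C6 silyl enol ether)
Conditions: Me2CuLi (from MeLi and CuI), Me3SiCl, THF, −78 → −30 °C; Et3N quench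
Reagents that add atoms: methyllithium, [Li]C; chlorotrimethylsilane, C[Si](C)(C)Cl
Why: Conjugate addition of the cuprate, accelerated by Me3SiCl, in which methyl enters axially on the half-chair that keeps the C8 methyl and C9 chain equatorial and therefore anti to the C8 methyl and syn to the C9 chain, which sets C10 (methyl β, C1 α), and the enolate is trapped regiospecifically as the C5=C6 silyl enol ether.

Step 6
Reactants: 12 2-methylbut-3-yn-2-ol; 13 Co2(CO)8
Product: 14 hexacarbonyl[μ-(2-methylbut-3-yn-2-ol)]dicobalt, Co2(CO)6(HC≡CCMe2OH)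
Conditions: CH2Cl2, rt
Reagents that add atoms: none
Why: Ligand substitution, in which the alkyne displaces two CO ligands of Co2(CO)8 to give the bridged hexacarbonyl complex needed for the Nicholas reaction.

Step 7
Reactants: 11 silyl enol ether; 14 Co2(CO)6(HC≡CCMe2OH)
Product: 15 Co2(CO)6 complex of the C5-(2-methylbut-3-yn-2-yl) C6 ketone (C5 epimers)
Conditions: BF3·OEt2, CH2Cl2, −78 → −20 °C
Reagents that add atoms: none
Why: Nicholas reaction, in which BF3 ionises the cobalt-stabilised tertiary propargylic alcohol and the cation alkylates the silyl enol ether only at C5 without allene formation to form the C4–C5 bond, the C5 configuration being left open here because it is equilibrated in step 8.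

Step 8
Reactants: 15 cobalt-complexed alkynyl ketone
Product: 17 alkynyl keto alcohol (ring B cyclohexanone: H-5 α with the C(CH3)2C≡CH group equatorial, C6=O, C8 methyl α, C9 CH2CO2tBu β, C10 methyl β, C10 CH2OH α), via C5-epimeric alkynyl keto alcohol 16 (not isolated)
Conditions: (NH4)2Ce(NO3)6, acetone–H2O, 0 °C; then DBU, PhMe, 60 °C
Reagents that add atoms: none
Why: (NH4)2Ce(NO3)6 oxidatively decomplexes the alkyne and cleaves the PMB ether in the same pot, and DBU then epimerises C5 (α to the C6 ketone) to the thermodynamic isomer in which the bulky C4 group is equatorial and trans to the C10 hydroxymethyl group.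

Step 9
Reactants: 17 alkynyl keto alcohol
Product: 18 chloroalkynyl keto alcohol (C4–C≡C–Cl)
Conditions: NCS, AgOAc (cat.), acetone, 50 °C
Reagents that add atoms: N-chlorosuccinimide, O=C1CCC(=O)N1Cl
Why: Silver-catalysed electrophilic chlorination of the terminal alkyne through the silver acetylide, which leaves the ketone, alcohol and ester untouched.

Step 10
Reactants: 18 chloroalkynyl keto alcohol
Product: 19 (Z)-1,2-dichlorovinyl keto alcohol (C4–C3(Cl)=C2HCl with the C2 chlorine trans to C4)
Conditions: LiCl, AcOH, Pd(OAc)2 (cat.), MeCN, 40 °C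
Reagents that add atoms: lithium chloride, [Li+].[Cl-]
Why: Palladium-catalysed anti-hydrochlorination of the 1-chloroalkyne (trans-chloropalladation at C3 followed by protodepalladation at C2), which should give the (Z)-1,2-dichloroalkene with the C2 chlorine trans to C4.

Step 11
Reactants: 19 (Z)-1,2-dichlorovinyl keto alcohol
Product: 20 neopentyl iodide (C10 CH2I α; otherwise as 19)
Conditions: PPh3, I2, imidazole, PhMe, 80 °C
Reagents that add atoms: iodine, II
Why: Appel-type (Garegg–Samuelsson) iodination through the alkoxyphosphonium ion, in which heat compensates for the slow SN2 at the neopentyl carbon and no stereocentre is touched.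

Step 12
Reactants: 20 neopentyl iodide
Product: 21 trans-decalin keto ester: tert-butyl 2-(2α,3β-dichloro-4,4,8α,10β-tetramethyl-6-oxo-5α-decalin-9β-yl)acetate
Conditions: (Me3Si)3SiH and AIBN by syringe pump, PhMe (0.005 M), 90 °C
Reagents that add atoms: none
Why: The silyl radical abstracts iodine from C1 to give a primary neopentyl-type radical, which adds 6-endo-trig to C2 of the dichloroalkene to give the tertiary α-chloro radical at C3, and this takes hydrogen from the silane to carry the chain. The closest known reaction type is the reductive Giese-type alkyl radical cyclisation onto chloroalkenes, run as in the 6-endo ring closures of radical polyene cyclisations. Ring A closes 6-endo-trig because 5-exo attack would have to bond to the fully substituted C3 wedged against quaternary C4, and because 6-endo attack gives the more stabilised α-chloro radical. C2 is set in a chair transition state fused trans to ring B through the equatorial C10–C1 and C5–C4 bonds: the C2 chlorine, being trans to C4 across the double bond, is forced equatorial (2α), and any E isomer, which would have to place chlorine axial against the C10 and C4β methyl groups, should be drained into the Z isomer by reversible silyl-radical addition. C3 is set when the bulky silane delivers hydrogen axially from the α face, away from the axial 4β methyl group, which leaves chlorine equatorial (3β). The step needs cyclisation to outrun direct reduction of the C1 radical, which slow addition of the weak hydrogen donor, the Thorpe–Ingold effect of C4 and C10 and the absence of other acceptors or abstractable 1,5-hydrogens (the side chain is a plain ester) secure.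

Step 13
Reactants: 21 trans-decalin keto ester
Product: 22 7-en-6-one: tert-butyl 2-(2α,3β-dichloro-4,4,8,10β-tetramethyl-6-oxo-5α-decal-7-en-9β-yl)acetate
Conditions: IBX, DMSO–PhF, 70 °C
Reagents that add atoms: none
Why: IBX-mediated dehydrogenation of the ketone through its enol, which can form only towards C7 because C5 is a methine locked between two quaternary carbons, so that the 7-en-6-one results and the relay stereocentre C8 is deliberately removed.

Step 14
Reactants: 22 7-en-6-one
Product: 24 8(17)-en-6-one: tert-butyl 2-(2α,3β-dichloro-4,4,10β-trimethyl-8-methylidene-6-oxo-5α-decalin-9β-yl)acetate, via potassium dienolate 23 (not isolated)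
Conditions: KN(SiMe3)2, THF, −78 °C; then AcOH, −78 °C
Reagents that add atoms: none
Why: Deconjugative protonation, in which γ-deprotonation at the C17 methyl gives the extended dienolate and kinetic protonation at C7 delivers the β,γ-unsaturated ketone with the exocyclic C8=C17 alkene, while the two equatorial chlorides have no anti-periplanar hydrogen for E2.

Step 15
Reactants: 24 8(17)-en-6-one ester
Product: 25 diol: 2α,3β-dichloro-9β-(2-hydroxyethyl)-4,4,10β-trimethyl-8-methylidene-5α-decalin-6-ol (C6 epimers, 6β expected)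
Conditions: LiAlH4, THF, 0 °C → rt
Reagents that add atoms: none
Why: Hydride reduction of both the ester (to the C12 alcohol) and the C6 ketone, whose carbinol configuration is irrelevant because it is reoxidised in step 16, and secondary alkyl chlorides are inert at this temperature.

Step 16
Reactants: 25 diol
Product: 26 keto aldehyde: 2-(2α,3β-dichloro-4,4,10β-trimethyl-8-methylidene-6-oxo-5α-decalin-9β-yl)acetaldehyde
Conditions: Dess–Martin periodinane, pyridine, CH2Cl2, 0 °C → rt
Reagents that add atoms: none
Why: Dess–Martin oxidation of both alcohols under buffered, non-enolising conditions, which should return the C6 ketone without moving the C8=C17 double bond into conjugation and give the C12 aldehyde.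

Step 17
Reactants: 27 (R)-4-benzyloxazolidin-2-one; 28 methyl 4-chloro-4-oxobutanoate
Product: 30 (R)-4-benzyl-3-(4-methoxy-4-oxobutanoyl)oxazolidin-2-one, via N-lithio oxazolidinone 29 (not isolated)
Conditions: n-BuLi, THF, −78 °C; then 28
Reagents that add atoms: none
Why: N-acylation of the lithiated oxazolidinone by the acid chloride, which is far more reactive than the methyl ester.

Step 18
Reactants: 26 keto aldehyde; 30 (R)-4-benzyl-3-(4-methoxy-4-oxobutanoyl)oxazolidin-2-one
Product: 32 syn-aldol adduct (12S,13R; C13 bears CH2CO2Me and the acyl oxazolidinone), via boron enolate 31 (not isolated)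
Conditions: 30, Bu2BOTf, iPr2NEt, CH2Cl2, −78 → 0 °C; then 26, −78 → 0 °C; pH 7 buffer, MeOH, H2O2
Reagents that add atoms: none
Why: Evans syn-aldol reaction, in which the (Z)-boron enolate reacts through a Zimmerman–Traxler chair with one enolate face shielded by the (R)-benzyl auxiliary, which sets C12 (S) and C13 (R), and the aldehyde reacts in preference to the hindered C6 ketone.

Step 19
Reactants: 32 syn-aldol adduct
Product: 34 Haterumaimide B, via primary amide 33 (not isolated)
Conditions: NH3 (7 M in MeOH), THF, 0 °C → rt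
Reagents that add atoms: ammonia, N
Why: Ammonolysis of the N-acyl oxazolidinone gives the primary amide, whose nitrogen attacks the methyl ester in a 5-exo-trig acyl substitution to close the succinimide and release the auxiliary, with no stereocentre involved.

Compound list
1 | (R)-5-methylcyclohex-2-en-1-one | C[C@@H]1CC=CC(=O)C1 | starting material
2 | tert-butyl bromoacetate | CC(C)(C)OC(=O)CBr | starting material
3 | lithium cross-conjugated dienolate of 1 (O–C10=C9) | C[C@@H]1CC=CC(O[Li])=C1 | intermediate
4 | tert-butyl 2-[(1S,6R)-6-methyl-2-oxocyclohex-3-en-1-yl]acetate | C[C@@H]1CC=CC(=O)[C@H]1CC(=O)OC(C)(C)C | intermediate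
5 | (4-methoxyphenyl)methanol | COc1ccc(CO)cc1 | starting material
6 | tributyl(iodomethyl)stannane | CCCC[Sn](CCCC)(CCCC)CI | starting material
7 | tributyl{[(4-methoxybenzyl)oxy]methyl}stannane | CCCC[Sn](CCCC)(CCCC)COCc1ccc(OC)cc1 | intermediate
8 | {[(4-methoxybenzyl)oxy]methyl}lithium | [Li]COCc1ccc(OC)cc1 | intermediate
9 | tert-butyl 2-[(1S,6R)-2-hydroxy-2-{[(4-methoxybenzyl)oxy]methyl}-6-methylcyclohex-3-en-1-yl]acetate (C10 epimers) | C[C@@H]1CC=CC(O)(COCc2ccc(OC)cc2)[C@H]1CC(=O)OC(C)(C)C | intermediate
10 | tert-butyl 2-[(1S,6R)-2-{[(4-methoxybenzyl)oxy]methyl}-6-methyl-4-oxocyclohex-2-en-1-yl]acetate | C[C@@H]1CC(=O)C=C(COCc2ccc(OC)cc2)[C@H]1CC(=O)OC(C)(C)C | intermediate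
11 | tert-butyl 2-[(1S,2R,6R)-2-{[(4-methoxybenzyl)oxy]methyl}-2,6-dimethyl-4-(trimethylsilyloxy)cyclohex-3-en-1-yl]acetate | C[C@@H]1CC(O[Si](C)(C)C)=C[C@](C)(COCc2ccc(OC)cc2)[C@H]1CC(=O)OC(C)(C)C | intermediate
12 | 2-methylbut-3-yn-2-ol | CC(C)(O)C#C | starting material
13 | Co2(CO)8 | O=C=[Co](=C=O)(=C=O)(=C=O)[Co](=C=O)(=C=O)(=C=O)=C=O | starting material
14 | Co2(CO)6(HC≡CCMe2OH) | CC(C)(O)[C]12[CH]3[Co]1(=C=O)(=C=O)(=C=O)[Co]23(=C=O)(=C=O)=C=O | intermediate
15 | Co2(CO)6 complex of the C5-(2-methylbut-3-yn-2-yl) C6 ketone (C5 epimers; C10 methyl β, CH2OPMB α) | C[C@@H]1CC(=O)C(C(C)(C)[C]23[CH]4[Co]2(=C=O)(=C=O)(=C=O)[Co]34(=C=O)(=C=O)=C=O)[C@](C)(COCc2ccc(OC)cc2)[C@H]1CC(=O)OC(C)(C)C | intermediate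
16 | alkynyl keto alcohol, C5 epimers | C[C@@H]1CC(=O)C(C(C)(C)C#C)[C@](C)(CO)[C@H]1CC(=O)OC(C)(C)C | intermediate
17 | alkynyl keto alcohol, H-5 α (C4 group equatorial, trans to C10 CH2OH) | C[C@@H]1CC(=O)[C@@H](C(C)(C)C#C)[C@](C)(CO)[C@H]1CC(=O)OC(C)(C)C | intermediate
18 | chloroalkynyl keto alcohol | C[C@@H]1CC(=O)[C@@H](C(C)(C)C#CCl)[C@](C)(CO)[C@H]1CC(=O)OC(C)(C)C | intermediate
19 | (Z)-1,2-dichlorovinyl keto alcohol | C[C@@H]1CC(=O)[C@@H](C(C)(C)/C(Cl)=C/Cl)[C@](C)(CO)[C@H]1CC(=O)OC(C)(C)C | intermediate
20 | (Z)-1,2-dichlorovinyl keto neopentyl iodide | C[C@@H]1CC(=O)[C@@H](C(C)(C)/C(Cl)=C/Cl)[C@](C)(CI)[C@H]1CC(=O)OC(C)(C)C | intermediate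
21 | tert-butyl 2-(2α,3β-dichloro-4,4,8α,10β-tetramethyl-6-oxo-5α-decalin-9β-yl)acetate | C[C@@H]1CC(=O)[C@H]2C(C)(C)[C@@H](Cl)[C@H](Cl)C[C@]2(C)[C@H]1CC(=O)OC(C)(C)C | intermediate
22 | tert-butyl 2-(2α,3β-dichloro-4,4,8,10β-tetramethyl-6-oxo-5α-decal-7-en-9β-yl)acetate | CC1=CC(=O)[C@H]2C(C)(C)[C@@H](Cl)[C@H](Cl)C[C@]2(C)[C@H]1CC(=O)OC(C)(C)C | intermediate
23 | potassium extended dienolate of 22 (C6–O, C6=C7, C8=C17) | C=C1C=C(O[K])[C@H]2C(C)(C)[C@@H](Cl)[C@H](Cl)C[C@]2(C)[C@H]1CC(=O)OC(C)(C)C | intermediate
24 | tert-butyl 2-(2α,3β-dichloro-4,4,10β-trimethyl-8-methylidene-6-oxo-5α-decalin-9β-yl)acetate | C=C1CC(=O)[C@H]2C(C)(C)[C@@H](Cl)[C@H](Cl)C[C@]2(C)[C@H]1CC(=O)OC(C)(C)C | intermediate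
25 | 2α,3β-dichloro-9β-(2-hydroxyethyl)-4,4,10β-trimethyl-8-methylidene-5α-decalin-6-ol (C6 epimers) | C=C1CC(O)[C@H]2C(C)(C)[C@@H](Cl)[C@H](Cl)C[C@]2(C)[C@H]1CCO | intermediate
26 | 2-(2α,3β-dichloro-4,4,10β-trimethyl-8-methylidene-6-oxo-5α-decalin-9β-yl)acetaldehyde | C=C1CC(=O)[C@H]2C(C)(C)[C@@H](Cl)[C@H](Cl)C[C@]2(C)[C@H]1CC=O | intermediate
27 | (R)-4-benzyloxazolidin-2-one | O=C1N[C@H](Cc2ccccc2)CO1 | starting material
28 | methyl 4-chloro-4-oxobutanoate | COC(=O)CCC(Cl)=O | starting material
29 | N-lithio-(R)-4-benzyloxazolidin-2-one | [Li]N1[C@H](Cc2ccccc2)COC1=O | intermediate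
30 | (R)-4-benzyl-3-(4-methoxy-4-oxobutanoyl)oxazolidin-2-one | COC(=O)CCC(=O)N1[C@H](Cc2ccccc2)COC1=O | intermediate
31 | (Z)-dibutylboron enolate of 30 | COC(=O)C/C=C(\OB(CCCC)CCCC)N1[C@H](Cc2ccccc2)COC1=O | intermediate
32 | syn-aldol adduct (12S,13R) with methyl ester and (R)-benzyl oxazolidinone | C=C1CC(=O)[C@H]2C(C)(C)[C@@H](Cl)[C@H](Cl)C[C@]2(C)[C@H]1C[C@H](O)[C@@H](CC(=O)OC)C(=O)N1[C@H](Cc2ccccc2)COC1=O | intermediate
33 | (12S,13R) hydroxy primary amide methyl ester | C=C1CC(=O)[C@H]2C(C)(C)[C@@H](Cl)[C@H](Cl)C[C@]2(C)[C@H]1C[C@H](O)[C@@H](CC(=O)OC)C(N)=O | intermediate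
34 | Haterumaimide B | C=C1CC(=O)[C@H]2C(C)(C)[C@@H](Cl)[C@H](Cl)C[C@]2(C)[C@H]1C[C@H](O)[C@H]1CC(=O)NC1=O | target

Total step count: 19. Longest linear sequence: 16 steps (1, 3–5, 7–16, 18, 19).

Steps most likely to fail

Step 12. The primary C1 radical may be reduced by the silane before the slow 6-endo closure (simple deiodination), or the closure may show poor control at C2. The fallback makes the same ring bond by polar chemistry; it sets out from 18 and comes back at 21, and it is longer. Dess–Martin oxidation of 18 should give the chloroalkynyl keto aldehyde F1, and Ph3PAuNTf2-catalysed hydration of the chloroalkyne the α-chloromethyl ketone F2. An acid-mediated intramolecular aldol condensation (TsOH, benzene, reflux) between C2 and the non-enolisable C1 aldehyde then closes ring A to the 2-chloro-1-en-3-one F3. Conjugate reduction with [(Ph3P)CuH]6 and equilibration at C2 should give the 2α-chloro-3,6-dione F4. NaBH4 at −40 °C should reduce the more electrophilic α-chloro ketone from the α face to the 2α-chloro-3β-ol F5. Chlorosulfite formation with SOCl2 and TiCl4-catalysed collapse with retention would then give 21; this last substitution at the neopentyl C3 is the weak point of the fallback.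

Step 7. The tertiary propargylic cation may fail to attack C5, which sits next to quaternary C10, so that the silyl enol ether is simply desilylated and the cation eliminates to the enyne. The fallback builds C4 in two less congested bond formations; it sets out from 11 and comes back at 17. A Mukaiyama aldol addition of 11 to acetone (TiCl4, CH2Cl2, −78 °C) should give the β-hydroxy ketone F6, and dehydration (MsCl, Et3N, then DBU) the α-isopropylidene ketone F7. Conjugate alkynylation of this s-cis enone with Me2AlC≡CSiMe3 (Ni(acac)2 and i-Bu2AlH as catalysts, Et2O) creates quaternary C4, and protonation at the epimerisable C5 should give the silylalkyne F8. K2CO3 in MeOH gives the terminal alkyne F9, and DDQ removes the PMB group to reach 17.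

Step 19. The base may move the exocyclic C8=C17 double bond into conjugation with the C6 ketone during ammonolysis (and to a lesser degree during the aldol), or the imide closure may stall at the amide. The fallback postpones the C6 oxidation until the imide is in place; it sets out from 25 and ends at 34. Selective oxidation of the primary alcohol of 25 (TEMPO, PhI(OAc)2) should give the hydroxy aldehyde F10, and the Evans aldol with 31 the adduct F11, whose hindered axial C6 hydroxyl is left free. Silylation of the C12 hydroxyl (Et3SiCl, imidazole) gives the triethylsilyl ether F12, and NH3 in MeOH the silylated hydroxy imide F13, with no enolisable β,γ-unsaturated ketone present. Dess–Martin oxidation then gives the silylated keto imide F14, and HF·pyridine releases 34.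

Further compounds
F1 | step 12 | chloroalkynyl keto aldehyde (C10 CHO α) | C[C@@H]1CC(=O)[C@@H](C(C)(C)C#CCl)[C@](C)(C=O)[C@H]1CC(=O)OC(C)(C)C
F2 | step 12 | α-chloromethyl ketone keto aldehyde | C[C@@H]1CC(=O)[C@@H](C(C)(C)C(=O)CCl)[C@](C)(C=O)[C@H]1CC(=O)OC(C)(C)C
F3 | step 12 | ring A 2-chloro-1-en-3-one of the trans-decalin | C[C@@H]1CC(=O)[C@H]2C(C)(C)C(=O)C(Cl)=C[C@]2(C)[C@H]1CC(=O)OC(C)(C)C
F4 | step 12 | 2α-chloro-3,6-dione | C[C@@H]1CC(=O)[C@H]2C(C)(C)C(=O)[C@H](Cl)C[C@]2(C)[C@H]1CC(=O)OC(C)(C)C
F5 | step 12 | 2α-chloro-3β-hydroxy-6-one | C[C@@H]1CC(=O)[C@H]2C(C)(C)[C@@H](O)[C@H](Cl)C[C@]2(C)[C@H]1CC(=O)OC(C)(C)C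
F6 | step 7 | β-hydroxy ketone from acetone (C5 epimers) | C[C@@H]1CC(=O)C(C(C)(C)O)[C@](C)(COCc2ccc(OC)cc2)[C@H]1CC(=O)OC(C)(C)C
F7 | step 7 | α-isopropylidene ketone | C[C@@H]1CC(=O)C(=C(C)C)[C@](C)(COCc2ccc(OC)cc2)[C@H]1CC(=O)OC(C)(C)C
F8 | step 7 | silylalkyne PMB ether (H-5 α) | C[C@@H]1CC(=O)[C@@H](C(C)(C)C#C[Si](C)(C)C)[C@](C)(COCc2ccc(OC)cc2)[C@H]1CC(=O)OC(C)(C)C
F9 | step 7 | terminal alkyne PMB ether (H-5 α) | C[C@@H]1CC(=O)[C@@H](C(C)(C)C#C)[C@](C)(COCc2ccc(OC)cc2)[C@H]1CC(=O)OC(C)(C)C
F10 | step 19 | C6 hydroxy C12 aldehyde (C6 epimers) | C=C1CC(O)[C@H]2C(C)(C)[C@@H](Cl)[C@H](Cl)C[C@]2(C)[C@H]1CC=O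
F11 | step 19 | syn-aldol adduct with free C6 hydroxyl | C=C1CC(O)[C@H]2C(C)(C)[C@@H](Cl)[C@H](Cl)C[C@]2(C)[C@H]1C[C@H](O)[C@@H](CC(=O)OC)C(=O)N1[C@H](Cc2ccccc2)COC1=O
F12 | step 19 | C12 triethylsilyl ether of F11 | C=C1CC(O)[C@H]2C(C)(C)[C@@H](Cl)[C@H](Cl)C[C@]2(C)[C@H]1C[C@H](O[Si](CC)(CC)CC)[C@@H](CC(=O)OC)C(=O)N1[C@H](Cc2ccccc2)COC1=O
F13 | step 19 | C12 silylated succinimide with C6 hydroxyl | C=C1CC(O)[C@H]2C(C)(C)[C@@H](Cl)[C@H](Cl)C[C@]2(C)[C@H]1C[C@H](O[Si](CC)(CC)CC)[C@H]1CC(=O)NC1=O
F14 | step 19 | C12 silylated succinimide with C6 ketone | C=C1CC(=O)[C@H]2C(C)(C)[C@@H](Cl)[C@H](Cl)C[C@]2(C)[C@H]1C[C@H](O[Si](CC)(CC)CC)[C@H]1CC(=O)NC1=O
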